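## Retrosynthetic overview

- The four phenols are unmasked last. The 1,2-diketone comes from oxidation of a diarylalkyne, the alkyne from a Sonogashira coupling at a C8 bromide, and the bromide from bromination of the 5,7-dioxygenated ring A.
- The strategy rests on one feature: C2 is benzylic to ring B, and ring B carries a free hydroxyl at C4', para to the C1'–C2 bond. C2 can therefore be the exocyclic carbon of a para-quinone methide lying six atoms from the ring A phenol oxygen, so the O1–C2 bond is the key disconnection.
- The cyclisation precursor is a racemic 1-(4-hydroxyphenyl)-3-(2-hydroxyaryl)propan-1-ol. It comes from a Claisen–Schmidt condensation of a ring A aldehyde with a ring B acetophenone, then hydrogenation and hydride reduction.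
- Ring order: rings A and B are bought, the pyran ring is the only ring closed (step 6, which also sets C2), and the third arene arrives with the alkyne.

Key step: step 6

Assumption: the (R)-configured phosphoric acid is taken to give the 2S product. The sense of induction cannot be read from precedent for this cyclisation, so the (S)-catalyst is used instead if the first run shows the opposite sense.

## Route

Step 1
Reactants: 1 2,4,6-trihydroxybenzaldehyde
Product: 2 2-hydroxy-4,6-bis(methoxymethoxy)benzaldehyde
Conditions: MOMCl (2.2 equiv), i-Pr2NEt, CH2Cl2, 0 °C → rt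
Reagents that add atoms: chloromethyl methyl ether (MOMCl), COCCl
Why: MOM ether formation (O-alkylation of phenols) should stop at the 4,6-bis-ether, because the remaining ortho-hydroxyl is hydrogen-bonded to the aldehyde carbonyl and is the least nucleophilic of the three.

Step 2
Reactants: 2 2-hydroxy-4,6-bis(methoxymethoxy)benzaldehyde
Product: 3 2-(benzyloxy)-4,6-bis(methoxymethoxy)benzaldehyde
Conditions: BnBr, K2CO3, DMF, 60 °C
Reagents that add atoms: benzyl bromide, BrCc1ccccc1
Why: Williamson etherification under carbonate/DMF alkylates the chelated phenol, giving a benzyl ether that step 4 removes without touching the MOM ethers and that keeps the aldehyde from being deactivated as a phenoxide in step 3.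

Step 3
Reactants: 3 2-(benzyloxy)-4,6-bis(methoxymethoxy)benzaldehyde; 4 1-[4-(benzyloxy)phenyl]ethanone (4-benzyloxyacetophenone)
Product: 5 (E)-3-[2-(benzyloxy)-4,6-bis(methoxymethoxy)phenyl]-1-[4-(benzyloxy)phenyl]prop-2-en-1-one
Conditions: KOH (50% aq.), EtOH, rt
Reagents that add atoms: none
Why: Claisen–Schmidt condensation of the methyl ketone with the non-enolisable aldehyde should give the E-enone cleanly, since with both phenols capped neither partner is deactivated as a phenoxide.

Step 4
Reactants: 5 (E)-3-[2-(benzyloxy)-4,6-bis(methoxymethoxy)phenyl]-1-[4-(benzyloxy)phenyl]prop-2-en-1-one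
Product: 6 3-[2-hydroxy-4,6-bis(methoxymethoxy)phenyl]-1-(4-hydroxyphenyl)propan-1-one
Conditions: H2 (1 atm), 10% Pd/C, EtOAc, rt, stopped after 3 equiv of H2
Reagents that add atoms: none
Why: Catalytic hydrogenation saturates the enone C=C and hydrogenolyses both benzyl ethers in one operation, while the MOM ethers and the para-oxygenated aryl ketone should survive at 1 atm in a neutral solvent.

Step 5
Reactants: 6 3-[2-hydroxy-4,6-bis(methoxymethoxy)phenyl]-1-(4-hydroxyphenyl)propan-1-one
Product: 7 racemic 1-(4-hydroxyphenyl)-3-[2-hydroxy-4,6-bis(methoxymethoxy)phenyl]propan-1-ol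
Conditions: NaBH4 (excess), MeOH–THF, 0 °C → rt; sat. aq. NH4Cl quench; chromatography on Et3N-deactivated silica
Reagents that add atoms: none
Why: Borohydride reduction of the aryl ketone gives the carbinol as a racemate, which suffices because step 6 erases this centre, and the neutral work-up and base-washed silica are there to prevent an acid-triggered racemic cyclisation before the catalyst is present.

Step 6
Reactants: 7 racemic 1-(4-hydroxyphenyl)-3-[2-hydroxy-4,6-bis(methoxymethoxy)phenyl]propan-1-ol
Product: 9 (2S)-2-(4-hydroxyphenyl)-5,7-bis(methoxymethoxy)chroman, via para-quinone methide 8 (not isolated)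
Conditions: (R)-3,3'-bis(2,4,6-triisopropylphenyl)-1,1'-binaphthyl-2,2'-diyl hydrogen phosphate ((R)-TRIP, 10 mol%), 5 Å MS, PhMe (0.01 M), 0 °C
Reagents that add atoms: none
Why: Proposed new method: the phosphoric acid protonates the benzylic hydroxyl of 7 while the para-hydroxyl of ring B pushes out water, giving the planar para-quinone methide 8 from either carbinol enantiomer, and the ring A phenol oxygen then adds to the methide carbon in a 1,6-sense with rearomatisation of ring B. The closest known reaction type is the chiral phosphoric acid catalysed enantioselective 1,6-addition of external nucleophiles to para-quinone methides generated in situ from para-hydroxybenzyl alcohols; the intramolecular oxygen variant that delivers a 2-arylchroman has not been demonstrated. The pyran ring closes in the 6-exo-trig mode, the attacked C=C lying outside the ring being formed. The C2 configuration is set by the catalyst alone: the phosphate is expected to hydrogen-bond the quinone methide oxygen through P–OH and the attacking phenol O–H through P=O, so that one 2,4,6-triisopropylphenyl wall blocks one face of the methide. The step needs O-alkylation by the tethered phenol to outrun intermolecular Friedel–Crafts attack by electron-rich ring A carbons and tautomerisation of 8 to the 4-hydroxystyrene; the two-carbon tether brings only the phenol oxygen within reach (a ring A C–H carbon could close only a strained meta-bridged ring) and high dilution suppresses the bimolecular paths. A weak acid, molecular sieves and sub-ambient temperature are chosen so that 9 is not re-ionised at C2 after it forms.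

Step 7
Reactants: 9 (2S)-2-(4-hydroxyphenyl)-5,7-bis(methoxymethoxy)chroman
Product: 10 (2S)-5,7-bis(methoxymethoxy)-2-[4-(methoxymethoxy)phenyl]chroman
Conditions: MOMCl, i-Pr2NEt, CH2Cl2, 0 °C → rt
Reagents that add atoms: chloromethyl methyl ether (MOMCl), COCCl
Why: MOM ether formation at the only free phenol with an amine base (no metal hydride) keeps the concentration of the 4'-phenoxide low, so that base-induced ring opening at C2 (retro-oxa-1,6-addition) should not scramble the stereocentre, and it shields ring B for the next steps.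

Step 8
Reactants: 10 (2S)-5,7-bis(methoxymethoxy)-2-[4-(methoxymethoxy)phenyl]chroman
Product: 11 (2S)-8-bromo-5,7-bis(methoxymethoxy)-2-[4-(methoxymethoxy)phenyl]chroman
Conditions: NBS (1.0 equiv), CH2Cl2, –78 → –20 °C
Reagents that add atoms: N-bromosuccinimide, O=C1CCC(=O)N1Br
Why: Electrophilic aromatic bromination should take place on the triply oxygenated ring A in preference to ring B and at C8 in preference to C6, as is usual for 5,7-dialkoxyflavans (C6 is buttressed by two MOM ethers, C8 is flanked by the unhindered ring oxygen), with one equivalent at low temperature preventing dibromination.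

Step 9
Reactants: 12 4-ethynylphenol
Product: 13 1-ethynyl-4-(methoxymethoxy)benzene
Conditions: MOMCl, i-Pr2NEt, CH2Cl2, 0 °C → rt
Reagents that add atoms: chloromethyl methyl ether (MOMCl), COCCl
Why: MOM ether formation caps the phenol of the alkyne partner with the same group as the rest of the molecule, so one final operation removes all four.

Step 10
Reactants: 11 (2S)-8-bromo-5,7-bis(methoxymethoxy)-2-[4-(methoxymethoxy)phenyl]chroman; 13 1-ethynyl-4-(methoxymethoxy)benzene
Product: 14 (2S)-5,7-bis(methoxymethoxy)-2-[4-(methoxymethoxy)phenyl]-8-{[4-(methoxymethoxy)phenyl]ethynyl}chroman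
Conditions: PdCl2(MeCN)2 (5 mol%), XPhos (15 mol%), Cs2CO3, MeCN, 80 °C
Reagents that add atoms: none
Why: Copper-free Sonogashira coupling with a bulky, electron-rich biarylphosphine should allow oxidative addition of zerovalent palladium into the hindered, electron-rich C8–Br bond, and leaving out copper avoids alkyne homocoupling.

Step 11
Reactants: 14 (2S)-5,7-bis(methoxymethoxy)-2-[4-(methoxymethoxy)phenyl]-8-{[4-(methoxymethoxy)phenyl]ethynyl}chroman
Product: 15 1-{(2S)-5,7-bis(methoxymethoxy)-2-[4-(methoxymethoxy)phenyl]chroman-8-yl}-2-[4-(methoxymethoxy)phenyl]ethane-1,2-dione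
Conditions: KMnO4, NaHCO3, MgSO4, acetone–H2O, 0 °C → rt
Reagents that add atoms: potassium permanganate, [K+].[O-][Mn](=O)(=O)=O
Why: Buffered permanganate oxidation of a diarylalkyne to the 1,2-diketone (through a cyclic manganate ester) runs at neutral pH where MOM ethers and C2 are safe, and it is chosen over π-acidic divalent palladium in DMSO, which could cyclise the ortho-alkynylaryl MOM ether to a benzofuran.

Step 12
Reactants: 15 1-{(2S)-5,7-bis(methoxymethoxy)-2-[4-(methoxymethoxy)phenyl]chroman-8-yl}-2-[4-(methoxymethoxy)phenyl]ethane-1,2-dione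
Product: 16 1-[(2S)-5,7-dihydroxy-2-(4-hydroxyphenyl)chroman-8-yl]-2-(4-hydroxyphenyl)ethane-1,2-dione (target, CNP0332855.1)
Conditions: HCl (1.25 M in MeOH), MeOH, 0 °C → rt, under Ar
Reagents that add atoms: none
Why: Acid-catalysed acetal exchange removes the four MOM groups as dimethoxymethane, methanol trapping the methoxymethyl cation before it can alkylate C6, and dilute acid at or below room temperature should not ionise C2 because the C8 acyl group lowers the basicity of O1.

## Compound list

1 | 2,4,6-trihydroxybenzaldehyde | O=Cc1c(O)cc(O)cc1O | starting material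
2 | 2-hydroxy-4,6-bis(methoxymethoxy)benzaldehyde | O=Cc1c(O)cc(OCOC)cc1OCOC | intermediate
3 | 2-(benzyloxy)-4,6-bis(methoxymethoxy)benzaldehyde | O=Cc1c(OCc2ccccc2)cc(OCOC)cc1OCOC | intermediate
4 | 1-[4-(benzyloxy)phenyl]ethanone | CC(=O)c1ccc(OCc2ccccc2)cc1 | starting material
5 | (E)-3-[2-(benzyloxy)-4,6-bis(methoxymethoxy)phenyl]-1-[4-(benzyloxy)phenyl]prop-2-en-1-one | O=C(/C=C/c1c(OCc2ccccc2)cc(OCOC)cc1OCOC)c1ccc(OCc2ccccc2)cc1 | intermediate
6 | 3-[2-hydroxy-4,6-bis(methoxymethoxy)phenyl]-1-(4-hydroxyphenyl)propan-1-one | O=C(CCc1c(O)cc(OCOC)cc1OCOC)c1ccc(O)cc1 | intermediate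
7 | racemic 1-(4-hydroxyphenyl)-3-[2-hydroxy-4,6-bis(methoxymethoxy)phenyl]propan-1-ol | OC(CCc1c(O)cc(OCOC)cc1OCOC)c1ccc(O)cc1 | intermediate
8 | 4-{3-[2-hydroxy-4,6-bis(methoxymethoxy)phenyl]propylidene}cyclohexa-2,5-dien-1-one (para-quinone methide) | O=C1C=CC(=CCCc2c(O)cc(OCOC)cc2OCOC)C=C1 | intermediate (not isolated)
9 | (2S)-2-(4-hydroxyphenyl)-5,7-bis(methoxymethoxy)chroman | COCOc1cc(OCOC)c2c(c1)O[C@H](c1ccc(O)cc1)CC2 | intermediate
10 | (2S)-5,7-bis(methoxymethoxy)-2-[4-(methoxymethoxy)phenyl]chroman | COCOc1cc(OCOC)c2c(c1)O[C@H](c1ccc(OCOC)cc1)CC2 | intermediate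
11 | (2S)-8-bromo-5,7-bis(methoxymethoxy)-2-[4-(methoxymethoxy)phenyl]chroman | COCOc1cc(OCOC)c2c(c1Br)O[C@H](c1ccc(OCOC)cc1)CC2 | intermediate
12 | 4-ethynylphenol | C#Cc1ccc(O)cc1 | starting material
13 | 1-ethynyl-4-(methoxymethoxy)benzene | C#Cc1ccc(OCOC)cc1 | intermediate
14 | (2S)-5,7-bis(methoxymethoxy)-2-[4-(methoxymethoxy)phenyl]-8-{[4-(methoxymethoxy)phenyl]ethynyl}chroman | COCOc1cc(OCOC)c2c(c1C#Cc1ccc(OCOC)cc1)O[C@H](c1ccc(OCOC)cc1)CC2 | intermediate
15 | 1-{(2S)-5,7-bis(methoxymethoxy)-2-[4-(methoxymethoxy)phenyl]chroman-8-yl}-2-[4-(methoxymethoxy)phenyl]ethane-1,2-dione | COCOc1cc(OCOC)c2c(c1C(=O)C(=O)c1ccc(OCOC)cc1)O[C@H](c1ccc(OCOC)cc1)CC2 | intermediate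
16 | 1-[(2S)-5,7-dihydroxy-2-(4-hydroxyphenyl)chroman-8-yl]-2-(4-hydroxyphenyl)ethane-1,2-dione | O=C(C(=O)c1c(O)cc(O)c2c1O[C@H](c1ccc(O)cc1)CC2)c1ccc(O)cc1 | target

## Step count and risks

Total step count: 12. Longest linear sequence: 11 steps (steps 1–8 and 10–12 from compound 1); step 9 is a one-step branch.

Steps most likely to fail:

1. Step 6 (proposed new method). Ionisation of the secondary carbinol by a weak acid may be too slow at a temperature where facial discrimination is good. The quinone methide may tautomerise to the styrene or be captured intermolecularly. Reversible re-ionisation at C2 may erode the enantiomeric purity.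
 Fallback (known chemistry), setting out from compound 3 and returning at compound 10: aldehyde 3 would be condensed (KOH, EtOH) with 1-[4-(methoxymethoxy)phenyl]ethanone F1, itself made from 4-hydroxyacetophenone with MOMCl and i-Pr2NEt. This gives (E)-3-[2-(benzyloxy)-4,6-bis(methoxymethoxy)phenyl]-1-[4-(methoxymethoxy)phenyl]prop-2-en-1-one F2. Hydrogenation over 10% Pd/C saturates the alkene and frees only the ring A phenol, giving 3-[2-hydroxy-4,6-bis(methoxymethoxy)phenyl]-1-[4-(methoxymethoxy)phenyl]propan-1-one F3. Corey–Bakshi–Shibata reduction with (S)-2-methyl-CBS-oxazaborolidine and BH3·SMe2 (one extra equivalent for the phenol) should give (1R)-3-[2-hydroxy-4,6-bis(methoxymethoxy)phenyl]-1-[4-(methoxymethoxy)phenyl]propan-1-ol F4. Mitsunobu cyclisation (PPh3, DIAD, THF, 0 °C) then forms O1–C2 with inversion to give the 2S chroman 10, bypassing steps 3–7.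

2. Step 11. Permanganate may over-oxidise, cleaving the diketone C–C bond or degrading the electron-rich ring A, before the hindered alkyne is consumed.
 Fallback, setting out from compound 14 and returning at compound 15: semi-hydrogenation over Pd/CaCO3 poisoned with Pb(OAc)2 and quinoline would give (2S)-5,7-bis(methoxymethoxy)-2-[4-(methoxymethoxy)phenyl]-8-{(Z)-2-[4-(methoxymethoxy)phenyl]ethenyl}chroman F5. Dihydroxylation with catalytic OsO4 and NMO (acetone–H2O) gives 1-{(2S)-5,7-bis(methoxymethoxy)-2-[4-(methoxymethoxy)phenyl]chroman-8-yl}-2-[4-(methoxymethoxy)phenyl]ethane-1,2-diol F6 as a mixture of the two syn-diol diastereomers. Double Swern oxidation ((COCl)2, DMSO, Et3N, –78 °C) of both carbinols converges on diketone 15.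

3. Step 10. Oxidative addition into the doubly ortho-oxygenated C8–Br bond may be slow, so that hydrodebromination or alkyne oligomerisation competes.
 Fallback, setting out from compound 11 and returning at compound 14, with the roles of the partners reversed: bromine–lithium exchange (n-BuLi, THF, –78 °C) gives {(2S)-5,7-bis(methoxymethoxy)-2-[4-(methoxymethoxy)phenyl]chroman-8-yl}lithium F7. Quenching with DMF gives (2S)-5,7-bis(methoxymethoxy)-2-[4-(methoxymethoxy)phenyl]chroman-8-carbaldehyde F8. Ohira–Bestmann homologation (dimethyl (1-diazo-2-oxopropyl)phosphonate, K2CO3, MeOH) gives (2S)-8-ethynyl-5,7-bis(methoxymethoxy)-2-[4-(methoxymethoxy)phenyl]chroman F9. A classical Sonogashira coupling (PdCl2(PPh3)2, CuI, Et3N, THF, rt) with 1-iodo-4-(methoxymethoxy)benzene F10 (from 4-iodophenol, MOMCl and i-Pr2NEt) then gives alkyne 14; the aryl iodide undergoes easy oxidative addition and the hindered site sits on the alkyne.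

## Further compounds

F1 | step 6 | 1-[4-(methoxymethoxy)phenyl]ethanone | CC(=O)c1ccc(OCOC)cc1
F2 | step 6 | (E)-3-[2-(benzyloxy)-4,6-bis(methoxymethoxy)phenyl]-1-[4-(methoxymethoxy)phenyl]prop-2-en-1-one | O=C(/C=C/c1c(OCc2ccccc2)cc(OCOC)cc1OCOC)c1ccc(OCOC)cc1
F3 | step 6 | 3-[2-hydroxy-4,6-bis(methoxymethoxy)phenyl]-1-[4-(methoxymethoxy)phenyl]propan-1-one | O=C(CCc1c(O)cc(OCOC)cc1OCOC)c1ccc(OCOC)cc1
F4 | step 6 | (1R)-3-[2-hydroxy-4,6-bis(methoxymethoxy)phenyl]-1-[4-(methoxymethoxy)phenyl]propan-1-ol | O[C@H](CCc1c(O)cc(OCOC)cc1OCOC)c1ccc(OCOC)cc1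
F5 | step 11 | (2S)-5,7-bis(methoxymethoxy)-2-[4-(methoxymethoxy)phenyl]-8-{(Z)-2-[4-(methoxymethoxy)phenyl]ethenyl}chroman | COCOc1cc(OCOC)c2c(c1/C=C\c1ccc(OCOC)cc1)O[C@H](c1ccc(OCOC)cc1)CC2
F6 | step 11 | 1-{(2S)-5,7-bis(methoxymethoxy)-2-[4-(methoxymethoxy)phenyl]chroman-8-yl}-2-[4-(methoxymethoxy)phenyl]ethane-1,2-diol (syn-diol, both diastereomers) | COCOc1cc(OCOC)c2c(c1C(O)C(O)c1ccc(OCOC)cc1)O[C@H](c1ccc(OCOC)cc1)CC2
F7 | step 10 | {(2S)-5,7-bis(methoxymethoxy)-2-[4-(methoxymethoxy)phenyl]chroman-8-yl}lithium | COCOc1cc(OCOC)c2c(c1[Li])O[C@H](c1ccc(OCOC)cc1)CC2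
F8 | step 10 | (2S)-5,7-bis(methoxymethoxy)-2-[4-(methoxymethoxy)phenyl]chroman-8-carbaldehyde | COCOc1cc(OCOC)c2c(c1C=O)O[C@H](c1ccc(OCOC)cc1)CC2
F9 | step 10 | (2S)-8-ethynyl-5,7-bis(methoxymethoxy)-2-[4-(methoxymethoxy)phenyl]chroman | COCOc1cc(OCOC)c2c(c1C#C)O[C@H](c1ccc(OCOC)cc1)CC2
F10 | step 10 | 1-iodo-4-(methoxymethoxy)benzene | COCOc1ccc(I)cc1
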